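## Retrosynthetic overview

1. Target 32 ⇐ oxidation of the side-chain carbinol (C1') of hydroxy lactone 31.
2. 31 ⇐ keto aldehyde 29: intramolecular allylboration (C3a–C8a, closes the seven-membered ring), then lactonisation in the same flask.
3. 29 ⇐ isoxazoline 26/24, made by the key late coupling: hydroxyl-directed nitrile oxide cycloaddition of fragment A (allylic alcohol 13, C6–C8a plus side chain) with fragment B (hydroximoyl chloride 21, C2–C5); it forms C5–C6 and C7–O.
4. 13 ⇐ vinylstannane 7 (from but-2-yn-1-ol and (Z)-1-bromopropene) + Weinreb amide 10 (from glyoxylic acid), then CBS reduction; 21 ⇐ 3,3-dimethoxypropanenitrile + methyl acrylate (Baylis–Hillman, allylic borylation).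
5. Ring order: isoxazoline (temporary) → cycloheptanone → γ-lactone.

Notation: target locants O1, C2, C3, C3a, C4–C8, C8a; side chain C1' (carbonyl) to C4'. TES = triethylsilyl; Bpin = 4,4,5,5-tetramethyl-1,3,2-dioxaborolan-2-yl.

Assumption: the C1' carbinol, which becomes the enone carbonyl in the last step, is carried from 6 to 31 with both configurations (racemic up to 12, about 1:1 epimers from 13 on) and is left undefined in the SMILES.

## Route

Step 1
Reactants: 1 but-2-yn-1-ol
Product: 2 (2E)-2-(tributylstannyl)but-2-en-1-ol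
Conditions: Bu3SnH, PdCl2(PPh3)2 (2 mol %), THF, rt
Reagents that add atoms: tributylstannane, CCCC[SnH](CCCC)CCCC
Why: Palladium-catalysed syn-hydrostannation of the propargylic alcohol puts tin next to the carbinol carbon with H cis to tin, which fixes the methyl cis to the CH2OH carbon (later C6-methyl cis to C1' on the C6=C7 alkene).

Step 2
Reactants: 2 (2E)-2-(tributylstannyl)but-2-en-1-ol
Product: 3 (2E)-2-(tributylstannyl)but-2-enal
Conditions: MnO2, CH2Cl2, rt
Reagents that add atoms: none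
Why: Allylic oxidation with activated MnO2 gives the enal without touching the vinylstannane or the alkene geometry.

Step 3
Reactants: 3 (2E)-2-(tributylstannyl)but-2-enal; 4 (1Z)-1-bromoprop-1-ene
Product: 6 (2E,5Z)-3-(tributylstannyl)hepta-2,5-dien-4-ol (racemic), via (1Z)-prop-1-en-1-yllithium 5 (not isolated)
Conditions: Li (2 equiv), Et2O, −10 °C; then 3, THF, −78 °C; H2O
Reagents that add atoms: none
Why: Reductive lithiation of the (Z)-bromide goes with retention and the alkenyllithium adds 1,2 to the enal (carbonyl addition), installing the (Z)-propenyl unit; the new C1' carbinol is racemic and ceases to be a stereocentre in step 19.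

Step 4
Reactants: 6 (2E,5Z)-3-(tributylstannyl)hepta-2,5-dien-4-ol
Product: 7 triethyl{[(2E,5Z)-3-(tributylstannyl)hepta-2,5-dien-4-yl]oxy}silane
Conditions: Et3SiCl, imidazole, CH2Cl2, 0 °C
Reagents that add atoms: chlorotriethylsilane, CC[Si](Cl)(CC)CC
Why: Silylation masks the C1' hydroxyl as an acid-labile TES ether so that only the C8 hydroxyl can later direct the cycloaddition.

Step 5
Reactants: 8 glyoxylic acid monohydrate
Product: 9 methyl 2,2-dimethoxyacetate
Conditions: MeOH, HC(OMe)3, H2SO4 (cat.), reflux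
Reagents that add atoms: methanol, CO; trimethyl orthoformate, COC(OC)OC
Why: Acid-catalysed Fischer esterification and acetalisation of the aldehyde hydrate, driven by the orthoformate as water scavenger, give the protected glyoxylate.

Step 6
Reactants: 9 methyl 2,2-dimethoxyacetate
Product: 10 N,2,2-trimethoxy-N-methylacetamide
Conditions: MeNH(OMe)·HCl, i-PrMgCl, THF, −20 → 0 °C
Reagents that add atoms: N,O-dimethylhydroxylamine hydrochloride, CNOC.Cl
Why: The chloromagnesium amide of N,O-dimethylhydroxylamine displaces methoxide from the ester (Weinreb amide formation).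

Step 7
Reactants: 7 triethyl{[(2E,5Z)-3-(tributylstannyl)hepta-2,5-dien-4-yl]oxy}silane; 10 N,2,2-trimethoxy-N-methylacetamide
Product: 12 (3E,5Z)-3-ethylidene-1,1-dimethoxy-4-[(triethylsilyl)oxy]hept-5-en-2-one (racemic), via vinyllithium 11 (not isolated)
Conditions: n-BuLi, THF, −78 °C; then 10, −78 → −20 °C; H2O
Reagents that add atoms: none
Why: Tin–lithium exchange keeps the alkene geometry and the vinyllithium acylates the Weinreb amide through a stable chelate that gives the ketone only on work-up (Weinreb ketone synthesis), forming the C7–C8 bond.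

Step 8
Reactants: 12 (3E,5Z)-3-ethylidene-1,1-dimethoxy-4-[(triethylsilyl)oxy]hept-5-en-2-one
Product: 13 (2R,3Z,5Z)-3-ethylidene-1,1-dimethoxy-4-[(triethylsilyl)oxy]hept-5-en-2-ol (4RS; ethylidene methyl cis to C4)
Conditions: (R)-Me-CBS oxazaborolidine (20 mol %), catecholborane, toluene, −78 °C
Reagents that add atoms: none
Why: Corey–Bakshi–Shibata reduction delivers hydride to the face set by the catalyst, assuming the branched alkenyl group acts as the large substituent, which sets C8 as R (the spatial arrangement of C8 in the target) in both C1' epimers.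

Step 9
Reactants: 14 3,3-dimethoxypropanenitrile
Product: 15 3,3-dimethoxypropanal
Conditions: i-Bu2AlH, CH2Cl2, −78 °C; aq. potassium sodium tartrate
Reagents that add atoms: water, O
Why: One hydride adds to the nitrile and the aluminium imide, stable at −78 °C, is hydrolysed on work-up to the aldehyde (partial nitrile reduction).

Step 10
Reactants: 15 3,3-dimethoxypropanal; 16 methyl prop-2-enoate
Product: 17 methyl 3-hydroxy-5,5-dimethoxy-2-methylidenepentanoate (racemic)
Conditions: DABCO (0.5 equiv), neat, rt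
Reagents that add atoms: none
Why: Morita–Baylis–Hillman reaction: the DABCO–acrylate zwitterion adds to the aldehyde and releases the amine to give the α-methylene-β-hydroxy ester, whose racemic carbinol is lost in step 12.

Step 11
Reactants: 17 methyl 3-hydroxy-5,5-dimethoxy-2-methylidenepentanoate
Product: 18 methyl 3-(acetyloxy)-5,5-dimethoxy-2-methylidenepentanoate (racemic)
Conditions: Ac2O, pyridine, DMAP (cat.), CH2Cl2, 0 °C → rt
Reagents that add atoms: acetic anhydride, CC(=O)OC(C)=O
Why: Acetylation turns the allylic alcohol into a leaving group for allylic substitution.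

Step 12
Reactants: 18 methyl 3-(acetyloxy)-5,5-dimethoxy-2-methylidenepentanoate
Product: 19 methyl (2E)-5,5-dimethoxy-2-[(Bpin)methyl]pent-2-enoate
Conditions: B2pin2, Pd2(dba)3 (2.5 mol %), toluene, 50 °C
Reagents that add atoms: bis(pinacolato)diboron, CC1(C)OB(OC1(C)C)B1OC(C)(C)C(C)(C)O1
Why: Oxidative addition of the allylic acetate to zerovalent palladium and transmetalation with the diboron put boron on the unsubstituted terminus (Miyaura-type allylic borylation), giving the thermodynamic E enoate in which C4 is cis to CH2B, a Z-crotyl-type boronate.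

Step 13
Reactants: 19 methyl (2E)-5,5-dimethoxy-2-[(Bpin)methyl]pent-2-enoate
Product: 20 methyl (2E)-5-(hydroxyimino)-2-[(Bpin)methyl]pent-2-enoate
Conditions: NH2OH·HCl, THF–H2O, 40 °C
Reagents that add atoms: hydroxylamine hydrochloride, NO.Cl
Why: The acidic hydroxylammonium salt opens the dimethyl acetal and traps the aldehyde at once as the oxime (acetal-to-oxime exchange), so the β,γ-unsaturated aldehyde never accumulates.

Step 14
Reactants: 20 methyl (2E)-5-(hydroxyimino)-2-[(Bpin)methyl]pent-2-enoate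
Product: 21 methyl (2E)-5-chloro-5-(hydroxyimino)-2-[(Bpin)methyl]pent-2-enoate
Conditions: NCS, DMF, 0 °C → rt
Reagents that add atoms: N-chlorosuccinimide, O=C1CCC(=O)N1Cl
Why: Electrophilic chlorination of the aldoxime carbon gives the hydroximoyl chloride, the storable nitrile oxide precursor.

Step 15
Reactants: 13 (2R,3Z,5Z)-3-ethylidene-1,1-dimethoxy-4-[(triethylsilyl)oxy]hept-5-en-2-ol; 21 methyl (2E)-5-chloro-5-(hydroxyimino)-2-[(Bpin)methyl]pent-2-enoate
Product: 24 methyl (2E)-4-[(4S,5S)-5-[(1R)-1-hydroxy-2,2-dimethoxyethyl]-4-methyl-5-{(2Z)-1-[(triethylsilyl)oxy]but-2-en-1-yl}-4,5-dihydro-1,2-oxazol-3-yl]-2-[(Bpin)methyl]but-2-enoate, via bromomagnesium alkoxide 22 (not isolated), via nitrile oxide 23 (not isolated)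
Conditions: i-PrOH (3.3 equiv), EtMgBr (3.0 equiv), CH2Cl2, 0 °C; then 21 (1.5 equiv, added over 2 h), 0 °C → rt; H2O
Reagents that add atoms: none
Why: Kanemasa hydroxyl-directed nitrile oxide cycloaddition (1,3-dipolar cycloaddition): magnesium bridges the C8 alkoxide and the dipole oxygen, so oxygen bonds to C7 and carbon to C6 on the alkene face syn to the alkoxide with the allylic hydrogen in the alkene plane, which sets C7 (O7 syn to O8) and, because the addition is suprafacial on an alkene whose methyl is cis to C1', C6.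

Step 16
Reactants: 24 isoxazoline alcohol (name as in step 15); 25 3-methylbutanoyl chloride
Product: 26 (1R)-2,2-dimethoxy-1-[(4S,5S)-3-{(2E)-3-(methoxycarbonyl)-4-(Bpin)but-2-en-1-yl}-4-methyl-5-{(2Z)-1-[(triethylsilyl)oxy]but-2-en-1-yl}-4,5-dihydro-1,2-oxazol-5-yl]ethyl 3-methylbutanoate
Conditions: pyridine, DMAP (cat.), CH2Cl2, 0 °C → rt
Reagents that add atoms: none
Why: DMAP-catalysed acylation of the only free hydroxyl (C8) installs the isovalerate without change at the stereocentre.

Step 17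
Reactants: 26 isoxazoline isovalerate (name as in step 16)
Product: 28 methyl (2E,6R,7S,8R)-7-hydroxy-9,9-dimethoxy-6-methyl-8-[(3-methylbutanoyl)oxy]-5-oxo-2-[(Bpin)methyl]-7-{(2Z)-1-[(triethylsilyl)oxy]but-2-en-1-yl}non-2-enoate, via hydroxy imine 27 (not isolated)
Conditions: SmI2 (3 equiv), THF, 0 °C; then B(OH)3, MeOH–H2O, rt
Reagents that add atoms: water, O
Why: SmI2 cleaves the weak N–O bond by single-electron transfer and boric acid hydrolyses the β-hydroxy imine to the β-hydroxy ketone (reductive isoxazoline opening), leaving C6 and C7 untouched; it must precede ring closure because a carbocycle spanning C5 and C7 of an intact isoxazoline would carry a bridgehead C=N.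

Step 18
Reactants: 28 β-hydroxy ketone (name as in step 17)
Product: 31 (3aS,6R,7R,8S,8aR)-7-hydroxy-7-[(2Z)-1-hydroxybut-2-en-1-yl]-6-methyl-3-methylidene-2,5-dioxooctahydro-2H-cyclohepta[b]furan-8-yl 3-methylbutanoate, via keto aldehyde 29 (not isolated), via boryl ether 30 (not isolated)
Conditions: TFA–H2O (9:1), CH2Cl2, 0 °C → rt
Reagents that add atoms: water, O
Why: Aqueous acid unmasks the C8a aldehyde and the C1' hydroxyl, and the Z-crotyl-type allylboronate then adds intramolecularly through a closed chair transition state (acid-accelerated allylboration) that makes H3a and H8a cis, the aldehyde is expected to react with its C8–O bond anti to the carbonyl (Cornforth arrangement, tether delivery) so that O8a ends trans to O8, and the cis borate closes onto the methyl ester to give the α-methylene lactone.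

Step 19
Reactants: 31 hydroxy lactone (name as in step 18)
Product: 32 (3aS,6R,7S,8S,8aR)-7-[(2Z)-but-2-enoyl]-7-hydroxy-6-methyl-3-methylidene-2,5-dioxooctahydro-2H-cyclohepta[b]furan-8-yl 3-methylbutanoate
Conditions: Dess–Martin periodinane, pyridine, CH2Cl2, 0 °C → rt
Reagents that add atoms: none
Why: Dess–Martin oxidation converts the secondary allylic C1' carbinol (both epimers) into the (Z)-enone without isomerising it, while the tertiary C7 hydroxyl cannot be oxidised.

## Compound list

1 | but-2-yn-1-ol | CC#CCO | starting material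
2 | (2E)-2-(tributylstannyl)but-2-en-1-ol | OC/C(=C\C)[Sn](CCCC)(CCCC)CCCC | intermediate
3 | (2E)-2-(tributylstannyl)but-2-enal | O=C/C(=C\C)[Sn](CCCC)(CCCC)CCCC | intermediate
4 | (1Z)-1-bromoprop-1-ene | C/C=C\Br | starting material
5 | (1Z)-prop-1-en-1-yllithium | C/C=C\[Li] | intermediate
6 | (2E,5Z)-3-(tributylstannyl)hepta-2,5-dien-4-ol (racemic) | C/C=C\C(O)/C(=C\C)[Sn](CCCC)(CCCC)CCCC | intermediate
7 | triethyl{[(2E,5Z)-3-(tributylstannyl)hepta-2,5-dien-4-yl]oxy}silane (racemic) | C/C=C\C(O[Si](CC)(CC)CC)/C(=C\C)[Sn](CCCC)(CCCC)CCCC | intermediate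
8 | glyoxylic acid monohydrate (2,2-dihydroxyacetic acid) | OC(O)C(=O)O | starting material
9 | methyl 2,2-dimethoxyacetate | COC(OC)C(=O)OC | intermediate
10 | N,2,2-trimethoxy-N-methylacetamide | COC(OC)C(=O)N(C)OC | intermediate
11 | {(2Z,5Z)-4-[(triethylsilyl)oxy]hepta-2,5-dien-3-yl}lithium (racemic) | C/C=C\C(O[Si](CC)(CC)CC)/C(=C\C)[Li] | intermediate
12 | (3E,5Z)-3-ethylidene-1,1-dimethoxy-4-[(triethylsilyl)oxy]hept-5-en-2-one (racemic) | C/C=C\C(O[Si](CC)(CC)CC)/C(=C\C)C(=O)C(OC)OC | intermediate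
13 | (2R,3Z,5Z)-3-ethylidene-1,1-dimethoxy-4-[(triethylsilyl)oxy]hept-5-en-2-ol (4RS) | C/C=C\C(O[Si](CC)(CC)CC)/C(=C\C)[C@@H](O)C(OC)OC | intermediate
14 | 3,3-dimethoxypropanenitrile | COC(OC)CC#N | starting material
15 | 3,3-dimethoxypropanal | COC(OC)CC=O | intermediate
16 | methyl prop-2-enoate (methyl acrylate) | C=CC(=O)OC | starting material
17 | methyl 3-hydroxy-5,5-dimethoxy-2-methylidenepentanoate (racemic) | COC(=O)C(=C)C(O)CC(OC)OC | intermediate
18 | methyl 3-(acetyloxy)-5,5-dimethoxy-2-methylidenepentanoate (racemic) | COC(=O)C(=C)C(OC(C)=O)CC(OC)OC | intermediate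
19 | methyl (2E)-5,5-dimethoxy-2-[(Bpin)methyl]pent-2-enoate | COC(=O)/C(CB1OC(C)(C)C(C)(C)O1)=C/CC(OC)OC | intermediate
20 | methyl (2E)-5-(hydroxyimino)-2-[(Bpin)methyl]pent-2-enoate | COC(=O)/C(CB1OC(C)(C)C(C)(C)O1)=C/CC=NO | intermediate
21 | methyl (2E)-5-chloro-5-(hydroxyimino)-2-[(Bpin)methyl]pent-2-enoate | COC(=O)/C(CB1OC(C)(C)C(C)(C)O1)=C/CC(Cl)=NO | intermediate
22 | bromomagnesium alkoxide of 13 | C/C=C\C(O[Si](CC)(CC)CC)/C(=C\C)[C@@H](O[Mg]Br)C(OC)OC | intermediate
23 | (3E)-4-(methoxycarbonyl)-5-(Bpin)pent-3-enenitrile N-oxide | COC(=O)/C(CB1OC(C)(C)C(C)(C)O1)=C/CC#[N+][O-] | intermediate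
24 | methyl (2E)-4-[(4S,5S)-5-[(1R)-1-hydroxy-2,2-dimethoxyethyl]-4-methyl-5-{(2Z)-1-[(triethylsilyl)oxy]but-2-en-1-yl}-4,5-dihydro-1,2-oxazol-3-yl]-2-[(Bpin)methyl]but-2-enoate (C1' epimers) | C/C=C\C(O[Si](CC)(CC)CC)[C@]1([C@@H](O)C(OC)OC)ON=C(C/C=C(/C(=O)OC)CB2OC(C)(C)C(C)(C)O2)[C@@H]1C | intermediate
25 | 3-methylbutanoyl chloride | CC(C)CC(=O)Cl | starting material
26 | (1R)-2,2-dimethoxy-1-[(4S,5S)-3-{(2E)-3-(methoxycarbonyl)-4-(Bpin)but-2-en-1-yl}-4-methyl-5-{(2Z)-1-[(triethylsilyl)oxy]but-2-en-1-yl}-4,5-dihydro-1,2-oxazol-5-yl]ethyl 3-methylbutanoate (C1' epimers) | C/C=C\C(O[Si](CC)(CC)CC)[C@]1([C@@H](OC(=O)CC(C)C)C(OC)OC)ON=C(C/C=C(/C(=O)OC)CB2OC(C)(C)C(C)(C)O2)[C@@H]1C | intermediate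
27 | 5-imino analogue of 28 (N–H ketimine, same configuration at C6, C7, C8) | C/C=C\C(O[Si](CC)(CC)CC)[C@@](O)([C@@H](OC(=O)CC(C)C)C(OC)OC)[C@@H](C)C(=N)C/C=C(/C(=O)OC)CB1OC(C)(C)C(C)(C)O1 | intermediate
28 | methyl (2E,6R,7S,8R)-7-hydroxy-9,9-dimethoxy-6-methyl-8-[(3-methylbutanoyl)oxy]-5-oxo-2-[(Bpin)methyl]-7-{(2Z)-1-[(triethylsilyl)oxy]but-2-en-1-yl}non-2-enoate (C1' epimers) | C/C=C\C(O[Si](CC)(CC)CC)[C@@](O)([C@@H](OC(=O)CC(C)C)C(OC)OC)[C@@H](C)C(=O)C/C=C(/C(=O)OC)CB1OC(C)(C)C(C)(C)O1 | intermediate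
29 | methyl (2E,6R,7R,8R)-7-hydroxy-7-[(2Z)-1-hydroxybut-2-en-1-yl]-6-methyl-8-[(3-methylbutanoyl)oxy]-5,9-dioxo-2-[(Bpin)methyl]non-2-enoate (C1' epimers) | C/C=C\C(O)[C@@](O)([C@@H](OC(=O)CC(C)C)C=O)[C@@H](C)C(=O)C/C=C(/C(=O)OC)CB1OC(C)(C)C(C)(C)O1 | intermediate
30 | ring-closed boryl ether: cycloheptanone as in 31 but with the lactone open, C3a carrying C(=CH2)CO2Me cis to O-Bpin on C8a | C=C(C(=O)OC)[C@@H]1CC(=O)[C@H](C)[C@@](O)(C(O)/C=C\C)[C@@H](OC(=O)CC(C)C)[C@@H]1OB2OC(C)(C)C(C)(C)O2 | intermediate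
31 | (3aS,6R,7R,8S,8aR)-7-hydroxy-7-[(2Z)-1-hydroxybut-2-en-1-yl]-6-methyl-3-methylidene-2,5-dioxooctahydro-2H-cyclohepta[b]furan-8-yl 3-methylbutanoate (C1' epimers) | C=C1C(=O)O[C@@H]2[C@H]1CC(=O)[C@H](C)[C@@](O)(C(O)/C=C\C)[C@H]2OC(=O)CC(C)C | intermediate
32 | (3aS,6R,7S,8S,8aR)-7-[(2Z)-but-2-enoyl]-7-hydroxy-6-methyl-3-methylidene-2,5-dioxooctahydro-2H-cyclohepta[b]furan-8-yl 3-methylbutanoate | C=C1C(=O)O[C@@H]2[C@H]1CC(=O)[C@H](C)[C@@](O)(C(=O)/C=C\C)[C@H]2OC(=O)CC(C)C | target

## Step count and risks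

Total: 19 steps. Longest linear sequence: 11 steps (1–4, 7, 8, 15–19; the branch 9–14 followed by 15–19 is equally long).

Three steps most likely to fail:

Step 15. The dipolarophile is a hindered trisubstituted alkene, the nitrile oxide can dimerise, and the boronate has to survive magnesium alkoxides. Fallback, setting out from 18 and returning at 24: DABCO (cat.) in THF shifts the acetate to the primary position to give methyl (2E)-2-[(acetyloxy)methyl]-5,5-dimethoxypent-2-enoate F1. NH2OH·HCl and then NCS give methyl (2E)-2-[(acetyloxy)methyl]-5-(hydroxyimino)pent-2-enoate F2 and methyl (2E)-2-[(acetyloxy)methyl]-5-chloro-5-(hydroxyimino)pent-2-enoate F3. The magnesium-directed cycloaddition of F3 with 13 under the step 15 conditions gives the acetoxymethyl isoxazoline F4, and boron is introduced only then with B2pin2 and Pd2(dba)3 to reach 24.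

Step 17. SmI2 must spare the enoate and boronate, and ketone 28 carries a β,γ-double bond that can move into conjugation on handling. Fallback, from 26 back to 31: hydrolyse first (TFA–H2O, CH2Cl2, 0 °C) to the isoxazoline aldehyde F5, which cannot cyclise while the ring ties C5 to C7. Then Mo(CO)6 in MeCN–H2O at 80 °C cleaves the N–O bond, and the keto aldehyde released undergoes allylboration and lactonisation in the same flask to 31, so 28 is never isolated.

Step 18. The acid has to open an α-acyloxy acetal without retro-aldol or alkene migration next to the C5 ketone, and the facial selectivity at C8a (O8a trans to O8) has the least precedent in the route. Fallback, from 28 to 32: NaBH4 in MeOH at −40 °C reduces the C5 ketone to the C5 carbinol F6, removing the acidic C4 hydrogens and the retro-aldol path. The same acid treatment gives the C5-hydroxy lactone F7, and Dess–Martin periodinane in excess oxidises C5 and C1' together to 32.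

Further compounds
F1 | step 15 | methyl (2E)-2-[(acetyloxy)methyl]-5,5-dimethoxypent-2-enoate | COC(=O)/C(COC(C)=O)=C/CC(OC)OC
F2 | step 15 | methyl (2E)-2-[(acetyloxy)methyl]-5-(hydroxyimino)pent-2-enoate | COC(=O)/C(COC(C)=O)=C/CC=NO
F3 | step 15 | methyl (2E)-2-[(acetyloxy)methyl]-5-chloro-5-(hydroxyimino)pent-2-enoate | COC(=O)/C(COC(C)=O)=C/CC(Cl)=NO
F4 | step 15 | acetoxymethyl isoxazoline (24 with CH2OAc in place of CH2Bpin) | C/C=C\C(O[Si](CC)(CC)CC)[C@]1([C@@H](O)C(OC)OC)ON=C(C/C=C(/C(=O)OC)COC(C)=O)[C@@H]1C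
F5 | step 17 | isoxazoline aldehyde (26 with CHO in place of CH(OMe)2 and free C1' hydroxyl) | C/C=C\C(O)[C@]1([C@@H](OC(=O)CC(C)C)C=O)ON=C(C/C=C(/C(=O)OC)CB2OC(C)(C)C(C)(C)O2)[C@@H]1C
F6 | step 18 | C5 carbinol of 28 (C5 epimers) | C/C=C\C(O[Si](CC)(CC)CC)[C@@](O)([C@@H](OC(=O)CC(C)C)C(OC)OC)[C@@H](C)C(O)C/C=C(/C(=O)OC)CB1OC(C)(C)C(C)(C)O1
F7 | step 18 | C5-hydroxy lactone (31 with CHOH at C5) | C=C1C(=O)O[C@@H]2[C@H]1CC(O)[C@H](C)[C@@](O)(C(O)/C=C\C)[C@H]2OC(=O)CC(C)C
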